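**Retrosynthetic overview**

- Feature used: on ring A (the central caffeoyl ring) O3 carries the Z-enol ether and the neighbouring O4 is a free phenol. O3, O4 and the carboxyl carbon of the aryloxyacrylic acid can be tied into a six-membered aryl lactone (a 1,4-benzodioxin-2-one, C4–O4–C(=O)–Cα–O3–C3), in which Cα is a CH2 between O3 and an aryl-ester carbonyl.
- Last disconnections: the allyl groups on ring B, ring C and the danshensu carboxyl (Tsuji–Trost), and the O4–C(=O) lactone bond (hydroxide), which gives back the 4-OH and the acrylic acid.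
- Key disconnection: the Cα=Cβ bond of the enol ether, made by aldol condensation of the lactone CH2 with 3,4-bis(allyloxy)benzaldehyde; the ring dictates the Z geometry.
- Precursor: lactone C–O (carbodiimide), caffeate C–O to allyl-protected (R)-danshensu (Steglich), cinnamic C=C (Doebner), O3–CH2 (tert-butyl bromoacetate) on 4-O-PMB protocatechualdehyde.
- Ring order: the only ring formed is the benzodioxinone (step 7), used as a template in step 9 and opened in step 10; the single stereocentre comes from (R)-danshensu.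

Key step: step 9

Remark: ring A is the central caffeoyl ring (C1 bears the propenoate, O3 and O4 are its phenolic oxygens), ring B the catechol ring on the enol ether, ring C the danshensu catechol ring. Commercial danshensu sodium is taken to be the (R)-enantiomer, which is the configuration required. PMB = 4-methoxybenzyl; EDC·HCl = N-(3-dimethylaminopropyl)-N′-ethylcarbodiimide hydrochloride.

**Route**

Step 1
Reactants: 1 3,4-dihydroxybenzaldehyde
Product: 2 3-hydroxy-4-[(4-methoxybenzyl)oxy]benzaldehyde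
Conditions: PMBCl, NaHCO3, NaI (cat.), DMF, 40 °C
Reagents that add atoms: 4-methoxybenzyl chloride, COc1ccc(CCl)cc1
Why: Williamson etherification under weak-base control, in which NaHCO3 ionises only the 4-OH (acidified by the para formyl group), so that monoalkylation at O4 is expected.

Step 2
Reactants: 2 3-hydroxy-4-[(4-methoxybenzyl)oxy]benzaldehyde; 3 tert-butyl bromoacetate
Product: 4 tert-butyl 2-{5-formyl-2-[(4-methoxybenzyl)oxy]phenoxy}acetate
Conditions: K2CO3, DMF, rt
Reagents that add atoms: none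
Why: Williamson etherification (SN2) of the remaining 3-phenoxide with a primary α-bromo ester; the tert-butyl ester resists carbonate and the aldehyde cannot enolise.

Step 3
Reactants: 4 tert-butyl 2-{5-formyl-2-[(4-methoxybenzyl)oxy]phenoxy}acetate; 5 malonic acid
Product: 7 (E)-3-{3-(2-tert-butoxy-2-oxoethoxy)-4-[(4-methoxybenzyl)oxy]phenyl}acrylic acid, via arylidenemalonic acid 6 (not isolated)
Conditions: pyridine, piperidine (cat.), 85 °C
Reagents that add atoms: none
Why: Knoevenagel–Doebner condensation, in which the arylidenemalonic acid loses CO2 in hot pyridine to give the E-cinnamic acid, while the tert-butyl ester and the PMB ether are inert to amines.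

Step 4
Reactants: 8 sodium (R)-3-(3,4-dihydroxyphenyl)-2-hydroxypropanoate (danshensu sodium)
Product: 9 allyl (R)-3-[3,4-bis(allyloxy)phenyl]-2-hydroxypropanoate
Conditions: allyl bromide, K2CO3, DMF, rt
Reagents that add atoms: allyl bromide, C=CCBr
Why: Carbonate-mediated O-alkylation (SN2) of the carboxylate and both phenoxides; the secondary alcohol is not ionised by K2CO3 and stays free, and the chiral-pool stereocentre is not involved.

Step 5
Reactants: 7 (E)-3-{3-(2-tert-butoxy-2-oxoethoxy)-4-[(4-methoxybenzyl)oxy]phenyl}acrylic acid; 9 allyl (R)-3-[3,4-bis(allyloxy)phenyl]-2-hydroxypropanoate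
Product: 10 allyl (R)-3-[3,4-bis(allyloxy)phenyl]-2-{[(E)-3-{3-(2-tert-butoxy-2-oxoethoxy)-4-[(4-methoxybenzyl)oxy]phenyl}prop-2-enoyl]oxy}propanoate
Conditions: EDC·HCl, DMAP (cat.), CH2Cl2, 0 °C to rt
Reagents that add atoms: none
Why: Steglich esterification, in which the acid is activated as O-acylisourea and acylpyridinium and acylates the secondary alcohol with retention, because the C2–O bond of 9 is never broken.

Step 6
Reactants: 10 the PMB- and tert-butyl-protected caffeate of step 5
Product: 11 2-{5-[(E)-3-{[(R)-1-(allyloxy)-3-[3,4-bis(allyloxy)phenyl]-1-oxopropan-2-yl]oxy}-3-oxoprop-1-en-1-yl]-2-hydroxyphenoxy}acetic acid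
Conditions: TFA, anisole (excess), CH2Cl2, 0 °C to rt
Reagents that add atoms: none
Why: Acidolysis, in which TFA ionises the tert-butyl ester (to isobutene) and the aryl PMB ether (cation trapped by anisole in a Friedel–Crafts reaction), whereas allyl ethers, the allyl ester and the cinnamate are stable to TFA at room temperature.

Step 7
Reactants: 11 the hydroxy acid of step 6
Product: 12 allyl (R)-3-[3,4-bis(allyloxy)phenyl]-2-{[(E)-3-(2-oxo-2,3-dihydro-1,4-benzodioxin-6-yl)prop-2-enoyl]oxy}propanoate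
Conditions: EDC·HCl, DMAP (cat.), CH2Cl2 (0.01 M), 0 °C to rt
Reagents that add atoms: none
Why: Carbodiimide (Steglich-type) lactonisation, in which the activated aryloxyacetic acid is captured by the neighbouring 4-OH in a favoured six-membered closure (6-exo-trig), with dilution suppressing dimers.

Step 8
Reactants: 1 3,4-dihydroxybenzaldehyde
Product: 13 3,4-bis(allyloxy)benzaldehyde
Conditions: allyl bromide, K2CO3, DMF, 60 °C
Reagents that add atoms: allyl bromide, C=CCBr
Why: Williamson etherification of both phenols with an excess of the allylic halide.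

Step 9
Reactants: 12 the ring A 1,4-benzodioxin-2-one caffeate of step 7; 13 3,4-bis(allyloxy)benzaldehyde
Product: 17 allyl (R)-3-[3,4-bis(allyloxy)phenyl]-2-{[(E)-3-{(3Z)-3-[3,4-bis(allyloxy)benzylidene]-2-oxo-2,3-dihydro-1,4-benzodioxin-6-yl}prop-2-enoyl]oxy}propanoate, via titanium enolate 14 (not isolated), via aldol adduct 15 (not isolated), via aldol mesylate 16 (not isolated)
Conditions: TiCl4, Et3N (1.1 equiv), CH2Cl2, −78 °C; then 13, −78 to −20 °C; aq. NH4Cl; crude: MsCl, Et3N, CH2Cl2, 0 °C to rt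
Reagents that add atoms: none
Why: Proposed new method: TiCl4 complexes the lactone carbonyl and Et3N removes a proton from C3 (the CH2 between the ring ether oxygen and the aryl-ester carbonyl) to give trichlorotitanium enolate 14, which adds to aldehyde 13; mesylation of aldol 15 and E1cB loss of methanesulfonate from 16 then give the exocyclic alkene, so that only the Cα=Cβ bond of the enol ether is made. The closest known reaction types are the Erlenmeyer azlactone condensation, the aldol condensation of benzofuran-3(2H)-ones with aryl aldehydes to aurones, and titanium-mediated aldol reactions of simple aryl esters; a 1,4-benzodioxin-2-one has not been used in this way. No ring is closed: the lactone ring, made in step 7, only holds the carbonyl and the ring oxygen in fixed positions around the new double bond. No stereocentre remains (the two centres of 15 and 16 vanish on elimination); the one new stereo element is the alkene geometry, which should be Z because in the E isomer ring B would lie against the lactone carbonyl oxygen whereas in the Z isomer it sits beside the ring ether oxygen, and the stepwise E1cB elimination lets the enolate reach the less strained arrangement. The selectivity needed is enolisation of the lactone CH2 and not of the tertiary α-hydrogen of the danshensu ester (which would endanger the (R) centre); the lactone CH2 is more acidic (aryl ester held in the lactone geometry, α-aryloxy group) and less hindered, and the base is kept near one equivalent at −78 °C. The allyl groups, the cinnamate and the allyl ester should not react with TiCl4/Et3N or MsCl/Et3N at these temperatures.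

Step 10
Reactants: 17 the (Z)-3-arylidene-1,4-benzodioxin-2-one of step 9
Product: 18 (Z)-2-{5-[(E)-3-{[(R)-1-(allyloxy)-3-[3,4-bis(allyloxy)phenyl]-1-oxopropan-2-yl]oxy}-3-oxoprop-1-en-1-yl]-2-hydroxyphenoxy}-3-[3,4-bis(allyloxy)phenyl]acrylic acid
Conditions: LiOH (2.1 equiv), THF/H2O, 0 °C; then 1 M HCl
Reagents that add atoms: lithium hydroxide, [Li+].[OH-]
Why: Saponification of an aryl ester, in which the lactone with its phenoxide leaving group should be attacked by hydroxide much faster than the conjugated secondary cinnamate at 0 °C, and once it is open the carboxylate and para-phenoxide deactivate the cinnamate further; the Z alkene and the (R) centre are not touched.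

Step 11
Reactants: 18 the penta-allyl seco acid of step 10
Product: 19 salvianolic acid H
Conditions: Pd(PPh3)4 (cat.), morpholine, THF, rt, under argon; then dilute HCl
Reagents that add atoms: none
Why: Tsuji–Trost deallylation, in which zerovalent palladium ionises the four aryl allyl ethers and the allyl ester to π-allyl complexes that morpholine captures, leaving both esters, both alkenes and the stereocentre untouched.

**Compound list**

1 | 3,4-dihydroxybenzaldehyde (protocatechualdehyde) | O=Cc1ccc(O)c(O)c1 | starting material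
2 | 3-hydroxy-4-[(4-methoxybenzyl)oxy]benzaldehyde | O=Cc1ccc(OCc2ccc(OC)cc2)c(O)c1 | intermediate
3 | tert-butyl bromoacetate | CC(C)(C)OC(=O)CBr | starting material
4 | tert-butyl 2-{5-formyl-2-[(4-methoxybenzyl)oxy]phenoxy}acetate | O=Cc1ccc(OCc2ccc(OC)cc2)c(OCC(=O)OC(C)(C)C)c1 | intermediate
5 | malonic acid | O=C(O)CC(=O)O | starting material
6 | 2-{3-(2-tert-butoxy-2-oxoethoxy)-4-[(4-methoxybenzyl)oxy]benzylidene}malonic acid (not isolated) | OC(=O)C(=Cc1ccc(OCc2ccc(OC)cc2)c(OCC(=O)OC(C)(C)C)c1)C(=O)O | intermediate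
7 | (E)-3-{3-(2-tert-butoxy-2-oxoethoxy)-4-[(4-methoxybenzyl)oxy]phenyl}acrylic acid | OC(=O)/C=C/c1ccc(OCc2ccc(OC)cc2)c(OCC(=O)OC(C)(C)C)c1 | intermediate
8 | sodium (R)-3-(3,4-dihydroxyphenyl)-2-hydroxypropanoate (danshensu sodium) | O[C@H](Cc1ccc(O)c(O)c1)C(=O)[O-].[Na+] | starting material
9 | allyl (R)-3-[3,4-bis(allyloxy)phenyl]-2-hydroxypropanoate | O[C@H](Cc1ccc(OCC=C)c(OCC=C)c1)C(=O)OCC=C | intermediate
10 | allyl (R)-3-[3,4-bis(allyloxy)phenyl]-2-{[(E)-3-{3-(2-tert-butoxy-2-oxoethoxy)-4-[(4-methoxybenzyl)oxy]phenyl}prop-2-enoyl]oxy}propanoate | O=C(/C=C/c1ccc(OCc2ccc(OC)cc2)c(OCC(=O)OC(C)(C)C)c1)O[C@H](Cc1ccc(OCC=C)c(OCC=C)c1)C(=O)OCC=C | intermediate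
11 | 2-{5-[(E)-3-{[(R)-1-(allyloxy)-3-[3,4-bis(allyloxy)phenyl]-1-oxopropan-2-yl]oxy}-3-oxoprop-1-en-1-yl]-2-hydroxyphenoxy}acetic acid | O=C(/C=C/c1ccc(O)c(OCC(=O)O)c1)O[C@H](Cc1ccc(OCC=C)c(OCC=C)c1)C(=O)OCC=C | intermediate
12 | allyl (R)-3-[3,4-bis(allyloxy)phenyl]-2-{[(E)-3-(2-oxo-2,3-dihydro-1,4-benzodioxin-6-yl)prop-2-enoyl]oxy}propanoate (key-step precursor) | O=C(/C=C/c1ccc2OC(=O)COc2c1)O[C@H](Cc1ccc(OCC=C)c(OCC=C)c1)C(=O)OCC=C | intermediate
13 | 3,4-bis(allyloxy)benzaldehyde | O=Cc1ccc(OCC=C)c(OCC=C)c1 | intermediate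
14 | trichlorotitanium enolate of 12 at the lactone C2–C3 (not isolated) | O=C(/C=C/c1ccc2OC(O[Ti](Cl)(Cl)Cl)=COc2c1)O[C@H](Cc1ccc(OCC=C)c(OCC=C)c1)C(=O)OCC=C | intermediate
15 | allyl (R)-3-[3,4-bis(allyloxy)phenyl]-2-{[(E)-3-(3-{[3,4-bis(allyloxy)phenyl](hydroxy)methyl}-2-oxo-2,3-dihydro-1,4-benzodioxin-6-yl)prop-2-enoyl]oxy}propanoate, mixture of diastereomers at lactone C3 and the carbinol carbon (not isolated) | O=C(/C=C/c1ccc2OC(=O)C(C(O)c3ccc(OCC=C)c(OCC=C)c3)Oc2c1)O[C@H](Cc1ccc(OCC=C)c(OCC=C)c1)C(=O)OCC=C | intermediate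
16 | methanesulfonate of 15, mixture of diastereomers at the same two carbons (not isolated) | O=C(/C=C/c1ccc2OC(=O)C(C(OS(C)(=O)=O)c3ccc(OCC=C)c(OCC=C)c3)Oc2c1)O[C@H](Cc1ccc(OCC=C)c(OCC=C)c1)C(=O)OCC=C | intermediate
17 | allyl (R)-3-[3,4-bis(allyloxy)phenyl]-2-{[(E)-3-{(3Z)-3-[3,4-bis(allyloxy)benzylidene]-2-oxo-2,3-dihydro-1,4-benzodioxin-6-yl}prop-2-enoyl]oxy}propanoate (key-step product) | O=C(/C=C/c1ccc2OC(=O)/C(=C/c3ccc(OCC=C)c(OCC=C)c3)Oc2c1)O[C@H](Cc1ccc(OCC=C)c(OCC=C)c1)C(=O)OCC=C | intermediate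
18 | (Z)-2-{5-[(E)-3-{[(R)-1-(allyloxy)-3-[3,4-bis(allyloxy)phenyl]-1-oxopropan-2-yl]oxy}-3-oxoprop-1-en-1-yl]-2-hydroxyphenoxy}-3-[3,4-bis(allyloxy)phenyl]acrylic acid | O=C(/C=C/c1ccc(O)c(O/C(=C\c2ccc(OCC=C)c(OCC=C)c2)C(=O)O)c1)O[C@H](Cc1ccc(OCC=C)c(OCC=C)c1)C(=O)OCC=C | intermediate
19 | salvianolic acid H | O=C(/C=C/c1ccc(O)c(O/C(=C\c2ccc(O)c(O)c2)C(=O)O)c1)O[C@H](Cc1ccc(O)c(O)c1)C(=O)O | target

**Step count and risks**

Total steps: 11. Longest linear sequence: 9 steps (steps 1, 2, 3, 5, 6, 7, 9, 10, 11).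

Step 9 (proposed new method). What may go wrong: enolisation at the α-hydrogen of the danshensu ester, with erosion of the (R) centre; retro-aldol before elimination; formation of the E-arylidene. Fallback by known chemistry (Horner–Wadsworth–Emmons olefination): it sets out from 9 and 2 and comes back at 18.
- Alcohol 9 is esterified with (diethoxyphosphoryl)acetic acid (EDC·HCl, DMAP) to the phosphonoacetate allyl (R)-3-[3,4-bis(allyloxy)phenyl]-2-{[(diethoxyphosphoryl)acetyl]oxy}propanoate F1.
- Olefination of aldehyde 2 with it (LiCl, DBU, MeCN) should give the E-caffeate with free 3-OH, allyl (R)-3-[3,4-bis(allyloxy)phenyl]-2-{[(E)-3-{3-hydroxy-4-[(4-methoxybenzyl)oxy]phenyl}prop-2-enoyl]oxy}propanoate F2.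
- O–H insertion of tert-butyl diazo(diethoxyphosphoryl)acetate into this phenol, catalysed by dirhodium tetraacetate Rh2(OAc)4 in warm toluene, should give the α-aryloxy phosphonoacetate allyl (R)-3-[3,4-bis(allyloxy)phenyl]-2-{[(E)-3-{3-[2-tert-butoxy-1-(diethoxyphosphoryl)-2-oxoethoxy]-4-[(4-methoxybenzyl)oxy]phenyl}prop-2-enoyl]oxy}propanoate F3. Insertion into the phenolic O–H is expected to outrun cyclopropanation of the allyl groups.
- A second olefination with aldehyde 13 (LiCl, DBU; the phosphonate C–H is by far the most acidic) should give tert-butyl (Z)-2-{5-[(E)-3-{[(R)-1-(allyloxy)-3-[3,4-bis(allyloxy)phenyl]-1-oxopropan-2-yl]oxy}-3-oxoprop-1-en-1-yl]-2-[(4-methoxybenzyl)oxy]phenoxy}-3-[3,4-bis(allyloxy)phenyl]acrylate F4. The Z isomer is the thermodynamically preferred one; any E isomer would be separated or equilibrated with catalytic I2.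
- TFA/anisole then removes the tert-butyl ester and the PMB ether to give 18.

Step 10. What may go wrong: hydroxide also cleaving the caffeate ester, or epimerisation at C2 of the danshensu unit under base. Loss of the allyl ester alone would be harmless, since step 11 removes it anyway. Fallback: it sets out from 17 and comes back at 19. The lactone is opened by alcoholysis instead of hydrolysis (allyl alcohol/THF, K2CO3 cat., 0 °C), which should give allyl (Z)-2-{5-[(E)-3-{[(R)-1-(allyloxy)-3-[3,4-bis(allyloxy)phenyl]-1-oxopropan-2-yl]oxy}-3-oxoprop-1-en-1-yl]-2-hydroxyphenoxy}-3-[3,4-bis(allyloxy)phenyl]acrylate F5. Any exchange at the danshensu allyl ester is degenerate. The step 11 conditions (Pd(PPh3)4, morpholine) then remove six allyl groups and give 19 directly.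

Step 6. What may go wrong: Friedel–Crafts benzylation of the allyloxy-substituted rings by the 4-methoxybenzyl cation, or acid-induced loss of allyl groups. Fallback: it sets out from 10 and comes back at 11. The PMB ether is removed oxidatively (DDQ, CH2Cl2/pH 7 buffer, 0 °C), which should give allyl (R)-3-[3,4-bis(allyloxy)phenyl]-2-{[(E)-3-[3-(2-tert-butoxy-2-oxoethoxy)-4-hydroxyphenyl]prop-2-enoyl]oxy}propanoate F6 with the tert-butyl ester intact. TFA/CH2Cl2 then cleaves only the tert-butyl ester, with no benzylic cation present, to give 11.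

**Further compounds**

F1 | step 9 | allyl (R)-3-[3,4-bis(allyloxy)phenyl]-2-{[(diethoxyphosphoryl)acetyl]oxy}propanoate | CCOP(=O)(OCC)CC(=O)O[C@H](Cc1ccc(OCC=C)c(OCC=C)c1)C(=O)OCC=C
F2 | step 9 | allyl (R)-3-[3,4-bis(allyloxy)phenyl]-2-{[(E)-3-{3-hydroxy-4-[(4-methoxybenzyl)oxy]phenyl}prop-2-enoyl]oxy}propanoate | O=C(/C=C/c1ccc(OCc2ccc(OC)cc2)c(O)c1)O[C@H](Cc1ccc(OCC=C)c(OCC=C)c1)C(=O)OCC=C
F3 | step 9 | allyl (R)-3-[3,4-bis(allyloxy)phenyl]-2-{[(E)-3-{3-[2-tert-butoxy-1-(diethoxyphosphoryl)-2-oxoethoxy]-4-[(4-methoxybenzyl)oxy]phenyl}prop-2-enoyl]oxy}propanoate (mixture at the phosphonate carbon) | O=C(/C=C/c1ccc(OCc2ccc(OC)cc2)c(OC(C(=O)OC(C)(C)C)P(=O)(OCC)OCC)c1)O[C@H](Cc1ccc(OCC=C)c(OCC=C)c1)C(=O)OCC=C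
F4 | step 9 | tert-butyl (Z)-2-{5-[(E)-3-{[(R)-1-(allyloxy)-3-[3,4-bis(allyloxy)phenyl]-1-oxopropan-2-yl]oxy}-3-oxoprop-1-en-1-yl]-2-[(4-methoxybenzyl)oxy]phenoxy}-3-[3,4-bis(allyloxy)phenyl]acrylate | O=C(/C=C/c1ccc(OCc2ccc(OC)cc2)c(O/C(=C\c2ccc(OCC=C)c(OCC=C)c2)C(=O)OC(C)(C)C)c1)O[C@H](Cc1ccc(OCC=C)c(OCC=C)c1)C(=O)OCC=C
F5 | step 10 | allyl (Z)-2-{5-[(E)-3-{[(R)-1-(allyloxy)-3-[3,4-bis(allyloxy)phenyl]-1-oxopropan-2-yl]oxy}-3-oxoprop-1-en-1-yl]-2-hydroxyphenoxy}-3-[3,4-bis(allyloxy)phenyl]acrylate | O=C(/C=C/c1ccc(O)c(O/C(=C\c2ccc(OCC=C)c(OCC=C)c2)C(=O)OCC=C)c1)O[C@H](Cc1ccc(OCC=C)c(OCC=C)c1)C(=O)OCC=C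
F6 | step 6 | allyl (R)-3-[3,4-bis(allyloxy)phenyl]-2-{[(E)-3-[3-(2-tert-butoxy-2-oxoethoxy)-4-hydroxyphenyl]prop-2-enoyl]oxy}propanoate | O=C(/C=C/c1ccc(O)c(OCC(=O)OC(C)(C)C)c1)O[C@H](Cc1ccc(OCC=C)c(OCC=C)c1)C(=O)OCC=C
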